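The earlier runs and the new flask are calculated from invented constants; the scatter is artificial.

The ratio of left-handed to right-handed product opened the meeting: the first speaker set 1.97 in the ochre run after 10.0 h beside 2.07 in the red run after 5.00 h, and noted that both runs then stand at 2.50 mM·h of catalyst-hours (free catalyst charged times time), with 26.2% and 26.5% of left-handed product as fractions of the charge, although red held more substrate.

the same everywhere: gas 10 mM (held)
- ochre: left-handed substrate 0.10 M; right-handed substrate 0.10 M; free catalyst 0.25 mM; temperature −20 °C; run made earlier
- blue: left-handed substrate 0.10 M; right-handed substrate 0.10 M; free catalyst 1 mM; temperature 5 °C; run made earlier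
- red: left-handed substrate 0.15 M; right-handed substrate 0.15 M; free catalyst 0.50 mM; temperature −20 °C; run made earlier
- larch: left-handed substrate 0.10 M; right-handed substrate 0.10 M; free catalyst 0.50 mM; temperature 5 °C; time 4.0 h
- elm: left-handed substrate 0.10 M; right-handed substrate 0.10 M; free catalyst 0.50 mM; temperature 25 °C; time 4.0 h
- ash: left-handed substrate 0.10 M; right-handed substrate 0.10 M; free catalyst 0.50 mM; temperature −15 °C; time 4.0 h

- ochre (time / h: left-handed product / %, right-handed product / %): 0.833: 2.8, 1.4; 1.33: 5.4, 1.1; 2.50: 8.9, 2.7; 3.00: 10.3, 4.3; 5.00: 15.9, 6.4; 6.00: 18.6, 8.8; 10.0: 26.2, 13.3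
- blue (time / h: left-handed product / %, right-handed product / %): 0.500: 21.9, 13.3; 1.00: 33.7, 24.4; 1.33: 37.8, 29.3; 2.00: 43.0, 37.5; 2.50: 45.8, 40.8; 3.00: 47.1, 43.8
- red (time / h: left-handed product / %, right-handed product / %): 2.50: 15.9, 6.8; 5.00: 26.5, 12.8; 6.00: 29.5, 15.1; 8.00: 34.5, 19.2; 10.0: 39.1, 23.1

(readings scatter by 0.3 percentage points)

- the flask with the highest excess of left-handed product over right-handed product ("all alike" if they lie within 1.5 percentage points) (larch / elm / ash / all alike)
- excess of left-handed product over right-handed product at the end, larch
- excess of left-handed product over right-handed product at the end, elm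
- excess of left-handed product over right-handed product at the end, ash

- free catalyst is single-handed; left-handed substrate and right-handed substrate are mirror images of each other, charged as a racemate, each of them at the stated concentration
- at the start none of the gas is in solution
- an excess is the difference of the two amounts in percent of their sum
- an excess is below zero if the other one leads

She therefore proposed the bite: minus the logarithm of the fraction of one substrate's own charge not turned into its product, per catalyst-hour. From ochre's last reading this is 0.297 /mM/h for the left-handed substrate and 0.124 /mM/h for the right-handed one, and from blue's first reading 1.15 /mM/h and 0.618 /mM/h. Taking the logarithms in proportion to temperature, she put ash at −15 °C at a left-handed bite of 0.389 /mM/h and a right-handed bite of 0.171 /mM/h, a selectivity factor of 2.27.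

The second speaker objected that blue, at 2.00 mM·h of catalyst-hours after 2.00 h, the count of larch, reads an excess of 6.83%, and 3.63% by 3.00 h, so she expected larch, which stands at the same 5 °C and takes 4.0 h, lower still and elm near zero. My own reckoning gives ash 27.1% and 14.5% of the two products, an excess of 30.3%, and puts ash first.

The forecast, which said of the blue run that “this points to product racemisation”, named ash first, with 5.5% for larch, −0.3% for elm and 31% for ash, slightly above my figure.

The flasks give 3.13% for larch, 0% for elm and 31.6% for ash, so ash leads.

    reagent + free catalyst + left-handed substrate → free catalyst + left-handed product (k = 1.50 × 10⁵ /M²/h, Ea = 36.0 kJ/mol)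
    reagent + free catalyst + right-handed substrate → free catalyst + right-handed product (k = 63000 /M²/h, Ea = 40.0 kJ/mol)
    left-handed substrate ⇌ right-handed substrate (k = 1.20 /h, Ea = 88.0 kJ/mol)
    free catalyst → spent catalyst (k = 0.140 /h, Ea = 90.0 kJ/mol)
    left-handed product ⇌ right-handed product (k = 0.680 /h, Ea = 87.0 kJ/mol)
    gas ⇌ reagent, rate k6*(csat - [reagent]) (kL = 130 /h)
    (constants at 5 °C)

The neighbouring flask is ash with 0.200 mM of free catalyst, held for the same 4.0 h. The two bites reckoned for ash, applied to its 0.800 mM·h of catalyst-hours, give 13.4% of left-handed product, 6.38% of right-handed product and an excess of 35.5%. That flask holds 14.3% and 6.64% of the two products at the end, and its excess is 36.5%.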